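**Assumption:** Furospongin-4 has no stereocentre and is achiral. "Single enantiomer" is therefore read as the single geometric isomer in the SMILES: central acid alkene 2Z (COOH cis to the furan-side chain) and the other three alkenes E.

## Retrosynthetic overview
1. Last step: an E-selective Wittig reaction brings in the methyl ester ready-made, so the acid and the ester never need to be differentiated or protected.
2. Key step: the obvious Still–Gennari/Ando HWE or allyl-sulfone coupling is avoided. The Z-acid comes from a 2-ynoic acid and allyl alcohol by Ru-catalysed "contra-electronic" syn addition of H and CH2CH2CHO across the alkyne.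
3. The ynoic acid comes from γ-alkylation of the but-2-ynoic acid dianion with a C15 furano-allylic bromide.
4. The bromide comes from dendrolasin by E-selective SeO2 oxidation. Dendrolasin comes from geranyl bromide and 3-furylmethyl Grignard, so one E-alkene is purchased.
5. Rings: the furan is the only ring and is bought intact. No ring is formed.

## Route

**Step 1**
Reactants: 1, furan-3-ylmethanol
Product: 2, 3-(chloromethyl)furan
Conditions: MsCl, LiCl, 2,4,6-collidine, DMF, 0 °C; use at once
Reagents that add atoms: lithium chloride, [Li+].[Cl-] (MsCl, CS(=O)(=O)Cl, activates the oxygen and is an equivalent chloride source)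
Why: In this Collington–Meyers chlorination the mesylate is displaced in situ by chloride (SN2) in a collidine-buffered, HCl-free medium that the furan tolerates; no stereo-element is involved.

**Step 2**
Reactants: 2, 3-(chloromethyl)furan; 3, geranyl bromide [(2E)-1-bromo-3,7-dimethylocta-2,6-diene]
Product: 4, dendrolasin, 3-[(3E)-4,8-dimethylnona-3,7-dien-1-yl]furan
Conditions: (i) 2, Mg, THF, 0 °C→rt; (ii) 3, Li2CuCl4 (5 mol %), THF, 0 °C
Reagents that add atoms: geranyl bromide (3), CC(C)=CCC/C(C)=C/CBr; nothing else
Why: In this Kochi-type Cu-catalysed Grignard/allylic halide coupling the furylmethyl nucleophile reacts at its exocyclic carbon and at the unhindered α-carbon of 3, because SN2′ would require attack at a fully substituted carbon, so the purchased E-alkene is retained.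

**Step 3**
Reactants: 4, dendrolasin
Product: 5, neotorreyol, (2E,6E)-9-(furan-3-yl)-2,6-dimethylnona-2,6-dien-1-ol
Conditions: SeO2 (0.3 equiv), t-BuOOH (3 equiv), salicylic acid (0.1 equiv), CH2Cl2, 0 °C→rt; then NaBH4, MeOH, 0 °C
Reagents that add atoms: selenium dioxide, O=[Se]=O; tert-butyl hydroperoxide, CC(C)(C)OO (terminal oxidant)
Why: Sharpless–Umbreit allylic oxidation (ene reaction, then [2,3]-shift) attacks the most nucleophilic and least hindered terminal isopropylidene and oxidises only the methyl trans to the chain, which sets the E-CH2OH alkene, and NaBH4 returns any over-oxidised enal.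

**Step 4**
Reactants: 5, neotorreyol
Product: 6, 3-[(3E,7E)-9-bromo-4,8-dimethylnona-3,7-dien-1-yl]furan
Conditions: MsCl, Et3N, THF, −40 °C; then LiBr, THF, 0 °C; use crude
Reagents that add atoms: lithium bromide, [Li+].[Br-]
Why: Mesylate/bromide SN2 exchange under acid-free conditions gives the primary allylic bromide without allylic transposition or E/Z erosion and spares the furan.

**Step 5**
Reactants: 6, allylic bromide; 7, but-2-ynoic acid
Product: 8, (6E,10E)-13-(furan-3-yl)-6,10-dimethyltrideca-6,10-dien-2-ynoic acid
Conditions: 7 (1.3 equiv), LDA (2.7 equiv), THF–DMPU, −78 °C, 1 h; then 6, −78→−20 °C; cold citric acid work-up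
Reagents that add atoms: but-2-ynoic acid (7), CC#CC(=O)O
Why: In this carboxylic acid dianion alkylation LiCH2C≡CCO2Li reacts with the soft primary allylic bromide by SN2 at the propargylic (γ) terminus remote from the carboxylate charge, which gives the free 1,5-enynoic acid in one operation without touching the existing alkenes.

**Step 6 (key step)**
Reactants: 8, ynoic acid; 9, allyl alcohol
Product: 10, (2Z,6E,10E)-13-(furan-3-yl)-6,10-dimethyl-2-(3-oxopropyl)trideca-2,6,10-trienoic acid
Conditions: [CpRu(MeCN)3]PF6 (10 mol %), 9 (3 equiv), degassed acetone (0.2 M), rt, slow addition of 8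
Reagents that add atoms: allyl alcohol (9), C=CCO
Why: Proposed new method: this applies two known variants of the Trost Ru alkene–alkyne (formal Alder-ene) coupling, namely α-alkylation of 2-ynoates and allyl alcohol as a β-formylethyl donor, to an unprotected 2-ynoic acid; CpRu+ binds the alkyne and the only monosubstituted alkene present, oxidative cyclisation places the electron-rich Ru on the electrophilic β-carbon C3 and forms the C2–CH2 bond, the only accessible β-H (the carbinol C–H) is eliminated to an enol that tautomerises to the aldehyde, and C3–H reductive elimination with retention delivers H and the new chain syn, which forces COOH cis to C4 (2Z), while the trisubstituted alkenes and the furan do not enter this cycle.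

**Step 7**
Reactants: 10, Z-acid aldehyde; 11, methyl 2-(triphenyl-λ5-phosphanylidene)propanoate
Product: 12, furospongin-4, (2Z,6E,10E)-13-(furan-3-yl)-2-[(3E)-5-methoxy-4-methyl-5-oxopent-3-en-1-yl]-6,10-dimethyltrideca-2,6,10-trienoic acid
Conditions: 11 (2.5 equiv), CH2Cl2, rt, 16 h; 5 % citric acid work-up
Reagents that add atoms: ylide 11, COC(=O)C(C)=P(c1ccccc1)(c1ccccc1)c1ccccc1
Why: The stabilised α-methyl ylide gives the E-enoate (typically ≥95:5) in a Wittig olefination; the first equivalent only deprotonates the COOH, the resulting carboxylate makes the Z-enoate inert to conjugate addition or isomerisation, and acidic work-up returns the free acid beside the methyl ester.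

## Compound list
1 | furan-3-ylmethanol | OCc1ccoc1 | starting material
2 | 3-(chloromethyl)furan | ClCc1ccoc1 | intermediate
3 | geranyl bromide | CC(C)=CCC/C(C)=C/CBr | starting material
4 | dendrolasin | CC(C)=CCC/C(C)=C/CCc1ccoc1 | intermediate
5 | neotorreyol | OC/C(C)=C/CC/C(C)=C/CCc1ccoc1 | intermediate
6 | 3-[(3E,7E)-9-bromo-4,8-dimethylnona-3,7-dien-1-yl]furan | BrC/C(C)=C/CC/C(C)=C/CCc1ccoc1 | intermediate
7 | but-2-ynoic acid | CC#CC(=O)O | starting material
8 | (6E,10E)-13-(furan-3-yl)-6,10-dimethyltrideca-6,10-dien-2-ynoic acid | OC(=O)C#CCC/C(C)=C/CC/C(C)=C/CCc1ccoc1 | intermediate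
9 | allyl alcohol | C=CCO | starting material
10 | (2Z,6E,10E)-13-(furan-3-yl)-6,10-dimethyl-2-(3-oxopropyl)trideca-2,6,10-trienoic acid | O=CCC/C(=C/CC/C(C)=C/CC/C(C)=C/CCc1ccoc1)C(=O)O | intermediate
11 | methyl 2-(triphenyl-λ5-phosphanylidene)propanoate | COC(=O)C(C)=P(c1ccccc1)(c1ccccc1)c1ccccc1 | starting material
12 | furospongin-4 | COC(=O)/C(C)=C/CC/C(=C/CC/C(C)=C/CC/C(C)=C/CCc1ccoc1)C(=O)O | target

## Summary
Total steps: 7. Longest linear sequence: 7 (1→2→4→5→6→8→10→12). No protecting groups are used.

**Steps most likely to fail, with fallbacks**
1. **Step 6.** The risks are β- rather than α-regiochemistry, catalyst inhibition by the free acid, and redox isomerisation of allyl alcohol.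
   - Fallback: replace the one-step coupling with stepwise syn-hydrometalation and cross-coupling.
   - Esterify 8 as its 2-(trimethylsilyl)ethyl ester, then run Pd(PPh3)4/Bu3SnH syn-hydrostannation, which places Sn at the α-carbon and the ester cis to the chain.
   - Carry out Sn→I exchange, then Negishi coupling with 2-(1,3-dioxolan-2-yl)ethylzinc bromide.
   - Hydrolyse the acetal, perform the Wittig reaction, and remove the ester with TBAF.
2. **Step 5.** The risks are α-attack to give an allenic acid, and proton transfer with alkyne/allene scrambling.
   - Fallback: build the alkyne before the carboxyl group.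
   - Alkylate lithiated 1-(trimethylsilyl)propyne with 6 (Corey–Kirst), then run CsF/CO2 desilylative carboxylation to 8.
3. **Step 3.** The risks are modest site selectivity and furan oxidation.
   - Fallback: oxidise before the furan is present.
   - Oxidise geranyl acetate with SeO2/t-BuOOH to 8-hydroxygeranyl acetate and protect it as the TBS ether.
   - Couple the allylic acetate with 3-furylmethylmagnesium chloride under Li2CuCl4 catalysis, then remove the TBS group with TBAF to reach 5.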